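The route rests on cutting C7–C8, the bond from the methylidene-bearing carbon (C7, attached to bromohydrin ring B) to the linker CH2 (C8, attached to diol ring A). The feature exploited is that C7=CH2 sits γ,δ to ring A's secondary carbinol carbon C10 (C10–C9–C8–C7): with C10 as a ketone, C8 is the β-carbon of a C9=C8 exo-methylene enone. A monovalent-rhodium-catalysed 1,4-addition of the ring B alkenylboronate to that enone forms C7–C8 and, after protonation and equilibration, sets C9 trans to the isopropenyl group. Both partners derive from the enantiomeric limonene-1,2-diols; hydroxyl-directed reduction of C10=O then gives the trans-diaxial diol.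

Key step: step 9

Remark: (4S)-limonene 1,2-oxide (cis/trans mixture) and (1S,2S,4R)-limonene-1,2-diol are taken as catalogue compounds; locants C7–C14 follow the overview (C11 = C(OH)CH3 and C14 = isopropenyl-bearing CH of ring A), and C1, C2, C4 in steps 1 and 4–6 are p-menthane locants.

Step 1
Reactants: 1 (4S)-limonene 1,2-oxide (cis/trans mixture)
Product: 2 (1R,2R,4S)-1-methyl-4-(prop-1-en-2-yl)cyclohexane-1,2-diol
Conditions: H2SO4 (0.05 M aq)/THF (1:1), 0 °C → rt
Reagents that add atoms: water, O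
Why: Acid-catalysed epoxide hydrolysis under the Fürst–Plattner rule: water opens the cis epoxide at C1 and the trans epoxide at C2, each trans-diaxially, so both diastereomers should converge on the one diol (C1 and C2 both R) while C4 is untouched and the cold dilute acid spares the isopropenyl group.

Step 2
Reactants: 2 (1R,2R,4S)-1-methyl-4-(prop-1-en-2-yl)cyclohexane-1,2-diol
Product: 3 (2R,5S)-2-hydroxy-2-methyl-5-(prop-1-en-2-yl)cyclohexan-1-one
Conditions: IBX (1.5 equiv), EtOAc, 75 °C
Reagents that add atoms: none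
Why: IBX oxidation of the secondary alcohol to the ketone; the tertiary alcohol cannot be oxidised, IBX does not cleave 1,2-diols, and no stereocentre is touched.

Step 3
Reactants: 3 (2R,5S)-2-hydroxy-2-methyl-5-(prop-1-en-2-yl)cyclohexan-1-one
Product: 6 (3R,6R)-6-hydroxy-6-methyl-2-methylidene-3-(prop-1-en-2-yl)cyclohexan-1-one, via Mannich base 4 (not isolated), via trimethylammonium iodide 5 (not isolated)
Conditions: LDA (2.2 equiv), THF, −78 °C; CH2=NMe2+ I− (1.5 equiv), −78 °C → rt; AcOH (1.1 equiv); MeI, rt; aq NaHCO3/CH2Cl2, rt; product used at once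
Reagents that add atoms: dimethylmethylideneammonium iodide, C=[N+](C)C.[I-]
Why: Mannich reaction of the alkoxide–enolate dianion (only the C9 methylene is enolisable because C11 is quaternary), then N-methylation and bicarbonate-induced E1cB (Hofmann-type) elimination should give the exo-methylene ketone; the transient C9 stereocentre is destroyed and the weak base should leave the γ-hydrogen at C14 alone.

Step 4
Reactants: 7 (1S,2S,4R)-1-methyl-4-(prop-1-en-2-yl)cyclohexane-1,2-diol
Product: 8 (3aS,6R,7aS)-3a-methyl-6-(prop-1-en-2-yl)hexahydro-1,3,2-benzodioxathiole 2-oxide (trans-fused cyclic sulfite; both configurations at sulfur)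
Conditions: SOCl2 (1.2 equiv), Et3N (2.5 equiv), CH2Cl2, 0 °C
Reagents that add atoms: thionyl chloride, O=S(Cl)Cl
Why: Cyclic sulfite formation from a 1,2-diol; the trans-fused five-membered ring closes through the accessible diequatorial chair or twist form, and since no C–O bond is broken all three carbon stereocentres are retained.

Step 5
Reactants: 8 cyclic sulfite
Product: 9 1-[(3aS,6R,7aS)-3a-methyl-2,2-dioxohexahydro-1,3,2-benzodioxathiol-6-yl]ethan-1-one (keto cyclic sulfate)
Conditions: RuCl3·xH2O (5 mol%), NaIO4 (4.5 equiv), MeCN/EtOAc/H2O (2:2:3), 0 °C → rt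
Reagents that add atoms: sodium periodate, [Na+].[O-]I(=O)(=O)=O
Why: RuO4 generated in situ should oxidise the sulfite to the sulfate and cleave the 1,1-disubstituted isopropenyl alkene to the methyl ketone in one operation (catalytic ruthenium tetroxide oxidation); no stereocentre is involved.

Step 6
Reactants: 9 keto cyclic sulfate
Product: 11 1-[(1R,3R,4S)-3-bromo-4-hydroxy-4-methylcyclohexyl]ethan-1-one, via lithium alkyl sulfate 10 (not isolated)
Conditions: LiBr (3 equiv), THF, 50 °C; then H2SO4 (cat.), H2O (2 equiv), THF, rt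
Reagents that add atoms: lithium bromide, [Li+].[Br-]
Why: SN2 opening of the cyclic sulfate by bromide at the secondary carbon C2 with inversion (S to R) should place bromine cis to the C1 oxygen, because that oxygen is part of the leaving group and cannot act as a neighbouring group; acid hydrolysis of the tertiary sulfate monoester by S–O cleavage then frees the alcohol with retention.

Step 7
Reactants: 11 1-[(1R,3R,4S)-3-bromo-4-hydroxy-4-methylcyclohexyl]ethan-1-one
Product: 12 1-[(1R,3R,4S)-3-bromo-4-hydroxy-4-methylcyclohexyl]ethenyl trifluoromethanesulfonate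
Conditions: LiHMDS (2.2 equiv), THF, −78 °C; N-(5-chloropyridin-2-yl)bis(trifluoromethanesulfonimide) (1.1 equiv), −78 °C; aq NH4Cl
Reagents that add atoms: N-(5-chloropyridin-2-yl)bis(trifluoromethanesulfonimide), Clc1ccc(nc1)N(S(=O)(=O)C(F)(F)F)S(=O)(=O)C(F)(F)F
Why: Kinetic deprotonation of the methyl group (after the alkoxide) and O-sulfonylation of the terminal enolate should give the 2-triflyloxy-1-alkene; at −78 °C the cis alkoxide/bromide pair cannot close to an epoxide, the equatorial bromide has no anti-periplanar hydrogen for E2, and the hindered tertiary alkoxide should not be triflated.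

Step 8
Reactants: 12 enol triflate
Product: 13 (1S,2R,4R)-2-bromo-1-methyl-4-[1-(4,4,5,5-tetramethyl-1,3,2-dioxaborolan-2-yl)ethenyl]cyclohexan-1-ol
Conditions: PdCl2(PPh3)2 (3 mol%), PPh3 (6 mol%), B2pin2 (1.1 equiv), KOPh (1.5 equiv), toluene, 50 °C
Reagents that add atoms: bis(pinacolato)diboron, CC1(C)OB(OC1(C)C)B1OC(C)(C)C(C)(C)O1
Why: Miyaura borylation: zerovalent palladium inserts into the alkenyl C–OTf bond far faster than into the unactivated secondary C–Br bond, phenoxide mediates boryl transfer, and the free tertiary alcohol is tolerated.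

Step 9
Reactants: 6 (3R,6R)-6-hydroxy-6-methyl-2-methylidene-3-(prop-1-en-2-yl)cyclohexan-1-one; 13 ring B alkenylboronate
Product: 14 (2R,3S,6R)-2-{2-[(1R,3R,4S)-3-bromo-4-hydroxy-4-methylcyclohexyl]prop-2-en-1-yl}-6-hydroxy-6-methyl-3-(prop-1-en-2-yl)cyclohexan-1-one
Conditions: [Rh(OH)(cod)]2 (3 mol%), 13 (1.5 equiv), 1,4-dioxane/H2O (10:1), 40 °C; then DBU (0.2 equiv), rt
Reagents that add atoms: none
Why: Transmetalation of 13 to the hydroxorhodium catalyst gives an α-branched alkenylrhodium that adds across the exocyclic C9=C8 bond of 6, delivering C7 to the unsubstituted carbon C8 and leaving an oxa-π-allyl rhodium enolate whose hydrolysis releases the ketone and regenerates Rh–OH. The closest known reaction type is the Hayashi–Miyaura 1,4-addition of alkenylboron reagents to enones, including α-methylene carbonyl acceptors. No ring is closed. The only new stereocentre, C9, is set by protonation and then put under thermodynamic control by DBU (C9 is the sole enolisable position): the C8 substituent should settle equatorial and trans to the isopropenyl group (C9 R), because the cis epimer would hold it axial and syn to the axial C11–OH. The step needs chemoselectivity for the enone over the isopropenyl group, the secondary bromide and the two tertiary alcohols, which the mild aqueous rhodium conditions secure; it also needs addition to outrun protodeboronation of 13 and double-bond migration in 6, which the unhindered terminal β-carbon, the fixed s-cis enone and the excess of 13 should secure.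

Step 10
Reactants: 14 coupled hydroxy ketone
Product: 15 (1R,2R,3R,4S)-3-{2-[(1R,3R,4S)-3-bromo-4-hydroxy-4-methylcyclohexyl]prop-2-en-1-yl}-1-methyl-4-(prop-1-en-2-yl)cyclohexane-1,2-diol
Conditions: Me4NBH(OAc)3 (5 equiv), MeCN/AcOH (1:1), −20 °C → rt
Reagents that add atoms: none
Why: Hydroxyl-directed (Saksena–Evans) reduction: the axial C11 hydroxyl exchanges onto boron and delivers hydride to the face of the C10 carbonyl on which it sits, so the new C10–OH should come out axial and trans to the C11–OH (C10 R); the reagent does not reduce unassisted ketones, which suppresses the sterically preferred attack from the other face and leaves the alkenes and the secondary bromide alone.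

Compound list
1 | (4S)-limonene 1,2-oxide, (4S)-1-methyl-4-(prop-1-en-2-yl)-7-oxabicyclo[4.1.0]heptane, cis/trans mixture | CC(=C)[C@H]1CCC2(C)OC2C1 | starting material
2 | (1R,2R,4S)-1-methyl-4-(prop-1-en-2-yl)cyclohexane-1,2-diol | CC(=C)[C@H]1CC[C@@](C)(O)[C@H](O)C1 | intermediate
3 | (2R,5S)-2-hydroxy-2-methyl-5-(prop-1-en-2-yl)cyclohexan-1-one | CC(=C)[C@H]1CC[C@@](C)(O)C(=O)C1 | intermediate
4 | (2R,5S)-6-[(dimethylamino)methyl]-2-hydroxy-2-methyl-5-(prop-1-en-2-yl)cyclohexan-1-one (Mannich base, C6 epimers) | CN(C)CC1[C@@H](C(=C)C)CC[C@@](C)(O)C1=O | intermediate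
5 | 1-[(3R,6S)-3-hydroxy-3-methyl-2-oxo-6-(prop-1-en-2-yl)cyclohexyl]-N,N,N-trimethylmethanaminium iodide (C1 epimers) | C[N+](C)(C)CC1[C@@H](C(=C)C)CC[C@@](C)(O)C1=O.[I-] | intermediate
6 | (3R,6R)-6-hydroxy-6-methyl-2-methylidene-3-(prop-1-en-2-yl)cyclohexan-1-one | C=C1[C@@H](C(=C)C)CC[C@@](C)(O)C1=O | intermediate
7 | (1S,2S,4R)-1-methyl-4-(prop-1-en-2-yl)cyclohexane-1,2-diol | CC(=C)[C@@H]1CC[C@](C)(O)[C@@H](O)C1 | starting material
8 | (3aS,6R,7aS)-3a-methyl-6-(prop-1-en-2-yl)hexahydro-1,3,2-benzodioxathiole 2-oxide (cyclic sulfite, sulfur epimers) | CC(=C)[C@@H]1CC[C@]2(C)OS(=O)O[C@H]2C1 | intermediate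
9 | 1-[(3aS,6R,7aS)-3a-methyl-2,2-dioxohexahydro-1,3,2-benzodioxathiol-6-yl]ethan-1-one (cyclic sulfate) | CC(=O)[C@@H]1CC[C@]2(C)OS(=O)(=O)O[C@H]2C1 | intermediate
10 | lithium (1S,2R,4R)-4-acetyl-2-bromo-1-methylcyclohexyl sulfate | CC(=O)[C@@H]1CC[C@](C)(OS(=O)(=O)[O-])[C@H](Br)C1.[Li+] | intermediate
11 | 1-[(1R,3R,4S)-3-bromo-4-hydroxy-4-methylcyclohexyl]ethan-1-one | CC(=O)[C@@H]1CC[C@](C)(O)[C@H](Br)C1 | intermediate
12 | 1-[(1R,3R,4S)-3-bromo-4-hydroxy-4-methylcyclohexyl]ethenyl trifluoromethanesulfonate | C=C(OS(=O)(=O)C(F)(F)F)[C@@H]1CC[C@](C)(O)[C@H](Br)C1 | intermediate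
13 | (1S,2R,4R)-2-bromo-1-methyl-4-[1-(4,4,5,5-tetramethyl-1,3,2-dioxaborolan-2-yl)ethenyl]cyclohexan-1-ol | C=C(B1OC(C)(C)C(C)(C)O1)[C@@H]1CC[C@](C)(O)[C@H](Br)C1 | intermediate
14 | (2R,3S,6R)-2-{2-[(1R,3R,4S)-3-bromo-4-hydroxy-4-methylcyclohexyl]prop-2-en-1-yl}-6-hydroxy-6-methyl-3-(prop-1-en-2-yl)cyclohexan-1-one | C=C(C[C@@H]1[C@@H](C(=C)C)CC[C@@](C)(O)C1=O)[C@@H]1CC[C@](C)(O)[C@H](Br)C1 | intermediate
15 | (1R,2R,3R,4S)-3-{2-[(1R,3R,4S)-3-bromo-4-hydroxy-4-methylcyclohexyl]prop-2-en-1-yl}-1-methyl-4-(prop-1-en-2-yl)cyclohexane-1,2-diol | C=C(C[C@@H]1[C@@H](C(=C)C)CC[C@@](C)(O)[C@@H]1O)[C@@H]1CC[C@](C)(O)[C@H](Br)C1 | target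

Total step count: 10 (ring A branch steps 1–3, ring B branch steps 4–8, union and finish steps 9–10).
Longest linear sequence: 7 steps (7 → 8 → 9 → 11 → 12 → 13 → 14 → 15; steps 4–10).

Steps most likely to fail

Step 9 (key coupling). Insertion of the hindered α-branched alkenylrhodium may be slow. Protodeboronation of 13, or rhodium-hydride-mediated migration of the exocyclic double bond of 6 into the ring towards C14, could then outrun the addition. The fallback sets out from 6, with 12 as partner, and comes back at 14; boron and triflate change sides. CuCl/NaOtBu/Xantphos-catalysed conjugate borylation of 6 with B2pin2 and MeOH (THF, rt; then DBU to equilibrate C9) should give (2R,3S,6R)-6-hydroxy-6-methyl-3-(prop-1-en-2-yl)-2-[(4,4,5,5-tetramethyl-1,3,2-dioxaborolan-2-yl)methyl]cyclohexan-1-one F1. A B-alkyl Suzuki–Miyaura coupling of F1 with 12 (Pd(OAc)2, RuPhos, K3PO4, toluene/H2O, 80 °C) should then form the same C7–C8 bond and give 14.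

Step 6 (cis-bromohydrin). Backside attack of bromide at the secondary carbon is hindered by the adjacent quaternary carbon and by the ring, so ionisation or attack at the tertiary C–O bond, or elimination, could take over. The fallback sets out from 7 and comes back at 11; it uses an open-chain sulfonate with a non-participating silyl ether instead of the cyclic sulfate.
- 7 is bis-silylated (TMSOTf, 2,6-lutidine, CH2Cl2) to [(1S,2S,4R)-1-methyl-4-(prop-1-en-2-yl)cyclohexane-1,2-diyl]bis(oxy)bis(trimethylsilane) F2.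
- K2CO3/MeOH at 0 °C should cleave only the less hindered secondary silyl ether, giving (1S,2S,5R)-2-methyl-5-(prop-1-en-2-yl)-2-[(trimethylsilyl)oxy]cyclohexan-1-ol F3.
- Tf2O/pyridine (−30 °C) gives (1S,2S,5R)-2-methyl-5-(prop-1-en-2-yl)-2-[(trimethylsilyl)oxy]cyclohexyl trifluoromethanesulfonate F4.
- Bu4NBr (toluene, 0 °C → rt) should displace the triflate with inversion to {[(1S,2R,4R)-2-bromo-1-methyl-4-(prop-1-en-2-yl)cyclohexyl]oxy}trimethylsilane F5.
- PPTS/MeOH frees (1S,2R,4R)-2-bromo-1-methyl-4-(prop-1-en-2-yl)cyclohexan-1-ol F6.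
- Ozonolysis of the isopropenyl group of F6 (O3, CH2Cl2, −78 °C; Me2S) gives 11.

Step 7 (enol triflate). The lithium alkoxide of the cis-bromohydrin may ring-contract (semipinacol shift) or be triflated at oxygen, and kinetic regiocontrol of enolisation may erode on warming. The fallback sets out from 11 and comes back at 12; the tertiary alcohol is masked for the enolate step. N-(Trimethylsilyl)imidazole (CH2Cl2, rt) should give 1-{(1R,3R,4S)-3-bromo-4-methyl-4-[(trimethylsilyl)oxy]cyclohexyl}ethan-1-one F7. LiHMDS (1.1 equiv) and the same triflimide reagent at −78 °C should give 1-{(1R,3R,4S)-3-bromo-4-methyl-4-[(trimethylsilyl)oxy]cyclohexyl}ethenyl trifluoromethanesulfonate F8. PPTS/MeOH then removes the silyl group to give 12.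

Further compounds
F1 | step 9 | (2R,3S,6R)-6-hydroxy-6-methyl-3-(prop-1-en-2-yl)-2-[(4,4,5,5-tetramethyl-1,3,2-dioxaborolan-2-yl)methyl]cyclohexan-1-one | CC1(C)OB(C[C@@H]2[C@@H](C(=C)C)CC[C@@](C)(O)C2=O)OC1(C)C
F2 | step 6 | [(1S,2S,4R)-1-methyl-4-(prop-1-en-2-yl)cyclohexane-1,2-diyl]bis(oxy)bis(trimethylsilane) | CC(=C)[C@@H]1CC[C@](C)(O[Si](C)(C)C)[C@@H](O[Si](C)(C)C)C1
F3 | step 6 | (1S,2S,5R)-2-methyl-5-(prop-1-en-2-yl)-2-[(trimethylsilyl)oxy]cyclohexan-1-ol | CC(=C)[C@@H]1CC[C@](C)(O[Si](C)(C)C)[C@@H](O)C1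
F4 | step 6 | (1S,2S,5R)-2-methyl-5-(prop-1-en-2-yl)-2-[(trimethylsilyl)oxy]cyclohexyl trifluoromethanesulfonate | CC(=C)[C@@H]1CC[C@](C)(O[Si](C)(C)C)[C@@H](OS(=O)(=O)C(F)(F)F)C1
F5 | step 6 | {[(1S,2R,4R)-2-bromo-1-methyl-4-(prop-1-en-2-yl)cyclohexyl]oxy}trimethylsilane | CC(=C)[C@@H]1CC[C@](C)(O[Si](C)(C)C)[C@H](Br)C1
F6 | step 6 | (1S,2R,4R)-2-bromo-1-methyl-4-(prop-1-en-2-yl)cyclohexan-1-ol | CC(=C)[C@@H]1CC[C@](C)(O)[C@H](Br)C1
F7 | step 7 | 1-{(1R,3R,4S)-3-bromo-4-methyl-4-[(trimethylsilyl)oxy]cyclohexyl}ethan-1-one | CC(=O)[C@@H]1CC[C@](C)(O[Si](C)(C)C)[C@H](Br)C1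
F8 | step 7 | 1-{(1R,3R,4S)-3-bromo-4-methyl-4-[(trimethylsilyl)oxy]cyclohexyl}ethenyl trifluoromethanesulfonate | C=C(OS(=O)(=O)C(F)(F)F)[C@@H]1CC[C@](C)(O[Si](C)(C)C)[C@H](Br)C1
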